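The tetrasubstituted C1=C10 alkene that joins the methylcyclopentane (C1–C5) to the seven-membered ring is read as the footprint of a Wagner–Meerwein shift. The precursor is a trans-fused decalin (eudesmane skeleton) whose equatorial C1 mesylate lies antiperiplanar to the C5–C10 ring-fusion bond. Ionisation moves C5 from C10 to C1, which contracts one cyclohexane to the cyclopentane, expands the other to the cycloheptene and places the alkene in one operation. The angular methyl at C10, erased in that step, first steers every face-selective event (C1, C4, C7, C8). The decalin is assembled by a catalytic enantioselective quinone Diels–Alder reaction.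

Key step: step 12

Remark: ring atoms are numbered as in eudesmanes and guaianes (C1–C15) in the Why lines; the names in the compound list use naphthalene or azulene locants.

Assumption: the (S)-configured oxazaborolidinium catalyst of step 3 is taken to give the (4aR) adduct; if the sense of induction is the opposite, its enantiomer is used and nothing else changes.

Step 1
Reactants: 1 2-methylbut-3-yn-2-ol
Product: 2 tert-butyldimethylsilyl ether of 2-methylbut-3-yn-2-ol
Conditions: TBSOTf, 2,6-lutidine, CH2Cl2, 0 → 23 °C
Reagents that add atoms: tert-butyldimethylsilyl trifluoromethanesulfonate (CC(C)(C)[Si](C)(C)OS(=O)(=O)C(F)(F)F)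
Why: Silyl ether formation with the silyl triflate masks the tertiary hydroxyl (the future C11 carbinol) as a robust ether; no stereocentre is involved.

Step 2
Reactants: 2 silyl ether of 2-methylbut-3-yn-2-ol
Product: 3 2-[2-(tert-butyldimethylsilyloxy)propan-2-yl]buta-1,3-diene
Conditions: ethylene (1 atm), Grubbs second-generation catalyst (5 mol%), toluene, 80 °C
Reagents that add atoms: ethylene (C=C)
Why: Ruthenium-carbene ene–yne cross-metathesis with ethylene should convert the terminal alkyne into the 2-substituted 1,3-diene, a propargylic silyl ether being a tolerated substituent.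

Step 3
Reactants: 3 2-substituted buta-1,3-diene; 4 2-methoxy-5-methyl-1,4-benzoquinone
Product: 6 trans-fused (4aR,8aR) methoxy ene-dione, via cis-fused cycloadduct 5 (not isolated)
Conditions: (S)-o-tolyl-CBS-oxazaborolidine·HNTf2 (20 mol%), CH2Cl2, −78 → −40 °C; then DBU (0.5 equiv), 0 → 23 °C
Reagents that add atoms: none
Why: Lewis-acid-catalysed Diels–Alder reaction in which the boron cation binds the more basic vinylogous-ester carbonyl of 4, so that the methoxy-free double bond reacts, the CH2 terminus next to the substituted diene carbon bonds to the quinone CH (side chain at the future C7) and the catalyst face selection sets the quaternary C10; DBU then epimerises the enolisable ring-fusion C5–H to the more stable trans-fused ene-dione.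

Step 4
Reactants: 6 trans-fused methoxy ene-dione
Product: 8 trans-fused (4aR,8aR) 1,4-dione, via 2-methoxy-1,4-dione 7 (not isolated)
Conditions: SmI2 (5 equiv), THF–MeOH, −78 → 0 °C
Reagents that add atoms: none
Why: Samarium diiodide single-electron reduction should first saturate the ene-dione C2=C3 bond and then cleave the resulting α-methoxy ketone through the C4 ketyl, leaving the isolated alkene, the silyl ether and both stereocentres untouched.

Step 5
Reactants: 8 trans-fused 1,4-dione
Product: 9 4-methylidene ketone (4aS,8aR)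
Conditions: Zn, CH2Br2, TiCl4, THF–CH2Cl2, 0 → 23 °C
Reagents that add atoms: dibromomethane (BrCBr)
Why: Takai–Lombardo methylenation is non-basic, so the enolisable C5–H should not epimerise, and it should react only at the C4 ketone because the C1 ketone is shielded by the adjacent quaternary C10.

Step 6
Reactants: 9 4-methylidene ketone
Product: 10 4β-methyl ketone (4S,4aS,8aR)
Conditions: H2 (1 atm), RhCl(PPh3)3 (5 mol%), benzene–EtOH, 23 °C
Reagents that add atoms: none
Why: Homogeneous hydrogenation with Wilkinson's catalyst should reduce only the exocyclic 1,1-disubstituted alkene and deliver hydrogen to C4 from the α-face, opposite the syn-axial angular methyl, which sets the axial 4β-methyl group.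

Step 7
Reactants: 10 4β-methyl ketone
Product: 11 equatorial 1β-alcohol (1R,4S,4aS,8aR)
Conditions: NaBH4, MeOH–CH2Cl2, 0 → 23 °C
Reagents that add atoms: none
Why: Borohydride reduction by axial hydride attack from the α-face, anti to the adjacent axial angular methyl, should give the equatorial alcohol cis to that methyl.

Step 8
Reactants: 11 equatorial 1β-alcohol
Product: 12 C1 methanesulfonate
Conditions: MsCl, Et3N, DMAP (cat.), CH2Cl2, 0 °C
Reagents that add atoms: methanesulfonyl chloride (CS(=O)(=O)Cl)
Why: Sulfonylation of the secondary alcohol installs the leaving group with retention at C1, and the equatorial neopentyl-type mesylate is inert to substitution under the conditions of the next steps.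

Step 9
Reactants: 12 C1 methanesulfonate
Product: 14 trans hydroxy mesylate (1R,4S,4aS,6S,7S,8aR), via secondary alkylborane 13 (not isolated)
Conditions: BH3·THF, THF, 0 → 23 °C; then NaOH, 30% H2O2, 0 °C
Reagents that add atoms: borane (B); hydrogen peroxide (OO)
Why: Hydroboration–oxidation adds H and B syn and anti-Markovnikov to the trisubstituted C7=C8 alkene from the α-face, away from the angular methyl that is 1,3-diaxial to C8, and stereoretentive oxidation should then give 7α-H and 8α-OH together, that is the side chain and the hydroxyl trans.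

Step 10
Reactants: 15 p-coumaric acid
Product: 17 (E)-4-(tert-butyldimethylsilyloxy)cinnamic acid, via bis-silylated coumarate 16 (not isolated)
Conditions: TBSCl (2.5 equiv), imidazole, DMF, 23 °C; then AcOH–THF–H2O, 23 °C
Reagents that add atoms: tert-butyldimethylsilyl chloride (CC(C)(C)[Si](C)(C)Cl)
Why: Exhaustive silylation followed by selective hydrolysis of the labile silyl ester should give the phenol-protected acid with the E-alkene unchanged.

Step 11
Reactants: 14 trans hydroxy mesylate; 17 silyl-protected coumaric acid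
Product: 18 C8 coumarate ester of the mesylate
Conditions: EDC·HCl, DMAP, CH2Cl2, 23 → 40 °C
Reagents that add atoms: none
Why: Steglich esterification acylates the only free hydroxyl with retention at C8, and the ester also keeps the C8 oxygen from triggering a fragmentation in the next step.

Step 12
Reactants: 18 C8 coumarate ester of the mesylate
Product: 20 bis-silylated guaiene ester, via guaianyl C10 cation 19 (not isolated)
Conditions: KOAc, AcOH, 80 °C
Reagents that add atoms: none
Why: Heating the equatorial C1 mesylate in buffered acetic acid should ionise the C1–O bond with assistance from the antiperiplanar C5–C10 σ-bond, so that C5 migrates from C10 to C1 (Wagner–Meerwein 1,2-alkyl shift, inversion at C1, retention at C5) to give the tertiary C10 cation 19, which loses the C1 proton to acetate. The closest known reaction type is the solvolytic hydronaphthalene-to-hydroazulene (eudesmane-to-guaiane) rearrangement of decalyl sulfonates. The cyclopentane C1–C5 is closed by ring contraction of the cyclohexane C1–C2–C3–C4–C5–C10 through the new C1–C5 bond, and the seven-membered ring arises in the same event by one-carbon expansion of the second cyclohexane as C1 is inserted between C5 and C10. No stereocentre is created: C4, C5, C7 and C8 are carried over, and the C1 and C10 centres that steered the earlier steps are erased. The step needs migration of C5 and not of the angular methyl or C9, which the rigid trans-decalin secures because only the C5–C10 bond is antiperiplanar to the equatorial leaving group, and relief of the 1,3-diaxial methyl–methyl strain assists it. It also needs proton loss towards C1, which gives the most substituted alkene.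

Step 13
Reactants: 20 bis-silylated guaiene ester
Product: 21 target (CNP0403230.1)
Conditions: HF·pyridine, pyridine, THF, 0 → 23 °C
Reagents that add atoms: none
Why: Fluoride-mediated cleavage of the aryl and the tertiary alkyl silyl ethers under pyridine-buffered conditions should leave the cinnamate ester, the tetrasubstituted alkene and all stereocentres intact.

Compound list
1 | 2-methylbut-3-yn-2-ol | CC(C)(O)C#C | starting material
2 | tert-butyldimethyl[(2-methylbut-3-yn-2-yl)oxy]silane | C#CC(C)(C)O[Si](C)(C)C(C)(C)C | intermediate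
3 | tert-butyldimethyl[(2-methyl-3-methylidenepent-4-en-2-yl)oxy]silane | C=CC(=C)C(C)(C)O[Si](C)(C)C(C)(C)C | intermediate
4 | 2-methoxy-5-methylcyclohexa-2,5-diene-1,4-dione | COC1=CC(=O)C(C)=CC1=O | starting material
5 | (4aR,8aS)-7-[2-(tert-butyldimethylsilyloxy)propan-2-yl]-2-methoxy-4a-methyl-4a,5,8,8a-tetrahydronaphthalene-1,4-dione (cis-fused) | O=C1C(OC)=CC(=O)[C@]2(C)CC=C(C(C)(C)O[Si](C)(C)C(C)(C)C)C[C@H]12 | intermediate
6 | (4aR,8aR)-7-[2-(tert-butyldimethylsilyloxy)propan-2-yl]-2-methoxy-4a-methyl-4a,5,8,8a-tetrahydronaphthalene-1,4-dione (trans-fused) | O=C1C(OC)=CC(=O)[C@]2(C)CC=C(C(C)(C)O[Si](C)(C)C(C)(C)C)C[C@@H]12 | intermediate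
7 | (4aR,8aR)-7-[2-(tert-butyldimethylsilyloxy)propan-2-yl]-2-methoxy-4a-methyl-2,3,4a,5,8,8a-hexahydronaphthalene-1,4-dione (both C2 epimers) | O=C1C(OC)CC(=O)[C@]2(C)CC=C(C(C)(C)O[Si](C)(C)C(C)(C)C)C[C@@H]12 | intermediate
8 | (4aR,8aR)-7-[2-(tert-butyldimethylsilyloxy)propan-2-yl]-4a-methyl-2,3,4a,5,8,8a-hexahydronaphthalene-1,4-dione | O=C1CCC(=O)[C@]2(C)CC=C(C(C)(C)O[Si](C)(C)C(C)(C)C)C[C@@H]12 | intermediate
9 | (4aS,8aR)-6-[2-(tert-butyldimethylsilyloxy)propan-2-yl]-8a-methyl-4-methylidene-3,4,4a,5,8,8a-hexahydronaphthalen-1(2H)-one | C=C1CCC(=O)[C@]2(C)CC=C(C(C)(C)O[Si](C)(C)C(C)(C)C)C[C@@H]12 | intermediate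
10 | (4S,4aS,8aR)-6-[2-(tert-butyldimethylsilyloxy)propan-2-yl]-4,8a-dimethyl-3,4,4a,5,8,8a-hexahydronaphthalen-1(2H)-one | C[C@H]1CCC(=O)[C@]2(C)CC=C(C(C)(C)O[Si](C)(C)C(C)(C)C)C[C@@H]12 | intermediate
11 | (1R,4S,4aS,8aR)-6-[2-(tert-butyldimethylsilyloxy)propan-2-yl]-4,8a-dimethyl-1,2,3,4,4a,5,8,8a-octahydronaphthalen-1-ol | C[C@H]1CC[C@@H](O)[C@]2(C)CC=C(C(C)(C)O[Si](C)(C)C(C)(C)C)C[C@@H]12 | intermediate
12 | (1R,4S,4aS,8aR)-6-[2-(tert-butyldimethylsilyloxy)propan-2-yl]-4,8a-dimethyl-1,2,3,4,4a,5,8,8a-octahydronaphthalen-1-yl methanesulfonate | C[C@H]1CC[C@@H](OS(C)(=O)=O)[C@]2(C)CC=C(C(C)(C)O[Si](C)(C)C(C)(C)C)C[C@@H]12 | intermediate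
13 | (1R,4S,4aS,6S,7S,8aR)-7-boranyl-6-[2-(tert-butyldimethylsilyloxy)propan-2-yl]-4,8a-dimethyldecahydronaphthalen-1-yl methanesulfonate | C[C@H]1CC[C@@H](OS(C)(=O)=O)[C@]2(C)C[C@H](B)[C@@H](C(C)(C)O[Si](C)(C)C(C)(C)C)C[C@@H]12 | intermediate
14 | (1R,4S,4aS,6S,7S,8aR)-6-[2-(tert-butyldimethylsilyloxy)propan-2-yl]-7-hydroxy-4,8a-dimethyldecahydronaphthalen-1-yl methanesulfonate | C[C@H]1CC[C@@H](OS(C)(=O)=O)[C@]2(C)C[C@H](O)[C@@H](C(C)(C)O[Si](C)(C)C(C)(C)C)C[C@@H]12 | intermediate
15 | (2E)-3-(4-hydroxyphenyl)prop-2-enoic acid (p-coumaric acid) | OC(=O)/C=C/c1ccc(O)cc1 | starting material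
16 | tert-butyldimethylsilyl (2E)-3-[4-(tert-butyldimethylsilyloxy)phenyl]prop-2-enoate | CC(C)(C)[Si](C)(C)OC(=O)/C=C/c1ccc(O[Si](C)(C)C(C)(C)C)cc1 | intermediate
17 | (2E)-3-[4-(tert-butyldimethylsilyloxy)phenyl]prop-2-enoic acid | OC(=O)/C=C/c1ccc(O[Si](C)(C)C(C)(C)C)cc1 | intermediate
18 | (2S,3S,4aS,5S,8R,8aR)-3-[2-(tert-butyldimethylsilyloxy)propan-2-yl]-5,8a-dimethyl-8-(methylsulfonyloxy)decahydronaphthalen-2-yl (2E)-3-[4-(tert-butyldimethylsilyloxy)phenyl]prop-2-enoate | C[C@H]1CC[C@@H](OS(C)(=O)=O)[C@]2(C)C[C@H](OC(=O)/C=C/c3ccc(O[Si](C)(C)C(C)(C)C)cc3)[C@@H](C(C)(C)O[Si](C)(C)C(C)(C)C)C[C@@H]12 | intermediate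
19 | tertiary C10 carbocation of the cis-fused hydroazulene (decahydroazulen-8-ylium, 8a-H cis to 3a-H) carrying the substituents of 20 | C[C+]1[C@@H]2CC[C@H](C)[C@@H]2C[C@H](C(C)(C)O[Si](C)(C)C(C)(C)C)[C@@H](OC(=O)/C=C/c2ccc(O[Si](C)(C)C(C)(C)C)cc2)C1 | intermediate
20 | (3S,3aS,5S,6S)-5-[2-(tert-butyldimethylsilyloxy)propan-2-yl]-3,8-dimethyl-1,2,3,3a,4,5,6,7-octahydroazulen-6-yl (2E)-3-[4-(tert-butyldimethylsilyloxy)phenyl]prop-2-enoate | CC1=C2CC[C@H](C)[C@@H]2C[C@H](C(C)(C)O[Si](C)(C)C(C)(C)C)[C@@H](OC(=O)/C=C/c2ccc(O[Si](C)(C)C(C)(C)C)cc2)C1 | intermediate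
21 | (3S,3aS,5S,6S)-5-(2-hydroxypropan-2-yl)-3,8-dimethyl-1,2,3,3a,4,5,6,7-octahydroazulen-6-yl (2E)-3-(4-hydroxyphenyl)prop-2-enoate | CC1=C2CC[C@H](C)[C@@H]2C[C@H](C(C)(C)O)[C@@H](OC(=O)/C=C/c2ccc(O)cc2)C1 | target

Total step count: 13. Longest linear sequence: 12 steps (steps 1–9 and 11–13); step 10 is a one-step side branch.

Steps most likely to fail

Step 12 (ring contraction and expansion). The proton may be lost unselectively from the C10 cation (towards C9 or the methyl group), a 1,2-hydride shift may move the charge to C1, or the neighbouring ester carbonyl may capture the cation. The fallback sets out from 18 and comes back at 20. Solvolysis in aqueous acetone buffered with NaHCO3 at 60 °C lets the same 1,2-shift take place but intercepts the cation with water, which should give the rearranged tertiary C10 carbinol F4. Dehydration of this carbinol with SOCl2 and pyridine at −20 °C, an anti elimination towards the C1 hydrogen, should then give 20.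

Step 3 (catalytic Diels–Alder reaction and epimerisation). Enantioface or regiochemical control may be insufficient when the bulky diene adds to the methyl-bearing double bond, or the acid catalyst may ionise the tertiary silyl ether of the diene. The fallback sets out from 3 and 4 and comes back at 6. The cycloaddition is run with achiral BF3·OEt2 in CH2Cl2 at −78 °C, where monodentate coordination at the same carbonyl should keep the regiochemistry; this gives 5 together with the enantiomeric cis adduct F1. DBU equilibration gives 6 together with the enantiomeric trans ene-dione F2, and preparative chromatography on a chiral stationary phase separates 6.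

Step 4 (tandem reduction and demethoxylation). Cleavage of the C–OMe bond may be incomplete, a ketone may be over-reduced or pinacol-coupled, or the ring fusion may epimerise. The fallback sets out from 6 and comes back at 8. Zinc dust in acetic acid reduces only the ene-dione double bond and 7 is isolated. DBU in CH2Cl2 then expels methanol by E1cB elimination to the methoxy-free ene-dione F3, and a second zinc–acetic acid reduction should give 8.

Further compounds
F1 | step 3 | (4aS,8aR)-7-[2-(tert-butyldimethylsilyloxy)propan-2-yl]-2-methoxy-4a-methyl-4a,5,8,8a-tetrahydronaphthalene-1,4-dione (enantiomer of 5) | O=C1C(OC)=CC(=O)[C@@]2(C)CC=C(C(C)(C)O[Si](C)(C)C(C)(C)C)C[C@@H]12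
F2 | step 3 | (4aS,8aS)-7-[2-(tert-butyldimethylsilyloxy)propan-2-yl]-2-methoxy-4a-methyl-4a,5,8,8a-tetrahydronaphthalene-1,4-dione (enantiomer of 6) | O=C1C(OC)=CC(=O)[C@@]2(C)CC=C(C(C)(C)O[Si](C)(C)C(C)(C)C)C[C@H]12
F3 | step 4 | (4aR,8aR)-7-[2-(tert-butyldimethylsilyloxy)propan-2-yl]-4a-methyl-4a,5,8,8a-tetrahydronaphthalene-1,4-dione | O=C1C=CC(=O)[C@]2(C)CC=C(C(C)(C)O[Si](C)(C)C(C)(C)C)C[C@@H]12
F4 | step 12 | 8-hydroxy derivative of 20 hydrated across C8=C8a (decahydroazulene, 8a-H cis to 3a-H, both C8 epimers) | CC1(O)[C@@H]2CC[C@H](C)[C@@H]2C[C@H](C(C)(C)O[Si](C)(C)C(C)(C)C)[C@@H](OC(=O)/C=C/c2ccc(O[Si](C)(C)C(C)(C)C)cc2)C1
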